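The decalin is opened at C3–C4 of ring A, so that ring B (C5–C10) can be taken from (S)-carvone. Its stereocentre is C5 with the correct hydrogen, its ketone marks C9, its ring methyl is C17 on C8, and its isopropenyl group holds C4 and C19. One ring-closing metathesis exploits the vicinal trans branches at C5 and C10 of ring B. It joins a butenyl arm on C10 (C1–C3) to an acrylate on C5, creating C3=C4, ring A and the trans fusion at once and leaving an enoate primed for C3 oxygenation and C4 methylation. The precursor is carvone carrying a C10 methyl, a trans C10 butenyl chain and a methyl acrylate instead of isopropenyl.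

Key step: step 8

Remark on the chemistry: labdane numbering is used from compound 1 onward (carvone C5 = C5, C6 = C10, C1 = C9, C2 = C8, C3 = C7, C4 = C6). "Upper face" is the face carrying H-5 and "lower face" the face carrying the C20 methyl. Compound 4 is assumed to be carried on as an epimer mixture, because its new centre is flattened again in step 2.

Step 1
Reactants: 1 (S)-(+)-carvone; 2 iodomethane
Product: 4 (5S)-6-methylcarvone as a mixture of epimers at the new centre, via carvone lithium dienolate 3 (not isolated)
Conditions: LiN(i-Pr)2 (LDA, 1.05 equiv), THF, −78 °C; MeI, −78 → 0 °C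
Reagents that add atoms: iodomethane (2), CI
Why: Kinetic α′-deprotonation of the enone and SN2 methylation of the cross-conjugated lithium dienolate (enolate alkylation) is routine for carvone, and the epimer mixture at the new centre is of no consequence because step 2 planarises it again.

Step 2
Reactants: 4 (5S)-6-methylcarvone; 5 4-iodobut-1-ene
Product: 7 (5R,6R)-6-(but-3-enyl)-6-methylcarvone, via 6-methylcarvone lithium dienolate 6 (not isolated)
Conditions: LiN(i-Pr)2 (1.1 equiv), THF, −78 → 0 °C; DMPU, 4-iodobut-1-ene (2 equiv), −78 °C → rt
Reagents that add atoms: 4-iodobut-1-ene (5), C=CCCI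
Why: Second enolate alkylation: the fully substituted dienolate 6 is shielded on one face by the neighbouring isopropenyl group, so the primary iodide (more reactive and less prone to E2 than the bromide, with DMPU loosening the lithium aggregate) should enter anti to it and set quaternary C10 with the butenyl chain trans and the methyl cis to the C5 substituent.

Step 3
Reactants: 7 (5R,6R)-6-(but-3-enyl)-6-methylcarvone
Product: 8 allylic chloride (side chain on C5 now C(=CH2)CH2Cl)
Conditions: Ca(OCl)2, solid CO2, CH2Cl2/H2O, 0 °C
Reagents that add atoms: calcium hypochlorite (chlorine source, acting as HOCl), [Ca+2].[O-]Cl.[O-]Cl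
Why: Ene-type allylic chlorination with HOCl is selective for the electron-richest, 1,1-disubstituted alkene over the monosubstituted butenyl and the electron-poor enone alkene, and it only moves the double bond inside the three-carbon side chain, so C5 is untouched.

Step 4
Reactants: 8 allylic chloride
Product: 10 allylic alcohol (side chain on C5 now C(=CH2)CH2OH), via allylic acetate 9 (not isolated)
Conditions: KOAc, n-Bu4NI (cat.), DMF, 60 °C; then MeOH, K2CO3 (cat.), rt, same flask
Reagents that add atoms: potassium acetate, CC(=O)[O-].[K+]
Why: SN2 displacement of the primary allylic chloride by acetate followed by carbonate-catalysed transesterification frees the alcohol under conditions too mild to disturb the enone or the quaternary centre.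

Step 5
Reactants: 10 allylic alcohol
Product: 11 enal (side chain on C5 now C(=CH2)CHO)
Conditions: MnO2 (activated, excess), CH2Cl2, rt
Reagents that add atoms: none
Why: MnO2 oxidises only allylic alcohols and stops at the aldehyde, giving the 2-substituted acrolein without touching the other alkenes.

Step 6
Reactants: 11 enal
Product: 12 acrylic acid (side chain on C5 now C(=CH2)CO2H)
Conditions: NaClO2, NaH2PO4, 2-methylbut-2-ene (excess), t-BuOH/H2O, 0 °C → rt
Reagents that add atoms: sodium chlorite, [Na+].[O-]Cl=O
Why: Pinnick oxidation converts enals into acrylic acids without double-bond migration, the excess 2-methylbut-2-ene intercepting the HOCl that would otherwise attack the alkenes.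

Step 7
Reactants: 12 acrylic acid; 2 iodomethane
Product: 13 dialkylated carvone acrylate (methyl ester; C10 methyl cis and C10 butenyl trans to the C5 acrylate)
Conditions: MeI, K2CO3, DMF, rt
Reagents that add atoms: iodomethane (2), CI
Why: Carboxylate O-alkylation with iodomethane under weak base is a mild esterification that avoids acid- or strong-base-induced migration of the acrylate double bond towards C5.

Step 8
Reactants: 13 dialkylated carvone acrylate
Product: 14 trans-fused bicyclic dienone ester (ring A C3=C4 enoate, ring B C7=C8 enone, H-5 and C20 anti)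
Conditions: RuCl2(SIMes)(=CH-C6H4-2-O-i-Pr) (second-generation Hoveyda–Grubbs catalyst, 5 mol %), 1,4-benzoquinone (10 mol %), toluene (0.005 M), 80 °C, argon sparge
Reagents that add atoms: none
Why: Ring-closing olefin metathesis: the ruthenium benzylidene first exchanges with the unhindered monosubstituted butenyl alkene, and the resulting alkylidene adds across the neighbouring acrylate C=CH2 through a ruthenacyclobutane whose cycloreversion gives the C3=C4 bond and a Ru=CH2 carrier, with ethene leaving the solution. The closest known reaction type is the metathesis closure of α-substituted acrylates onto terminal alkenes to give cyclic trisubstituted enoates and unsaturated lactones. Ring A closes as a six-membered carbocycle from a 1,7-diene whose two arms sit on the adjacent ring B carbons C5 and C10. No stereocentre is created; because the arms are trans and can both lie equatorial on ring B, only the trans-fused decalin can form, so the fusion is dictated by C5 (from carvone) and C10 (step 2). The step needs site selectivity among three alkenes and cyclisation in preference to dimerisation: the trisubstituted, electron-poor enone alkene is inert to the catalyst, the acrylate cannot homodimerise, high dilution, ethene removal and the short tether favour closure, and benzoquinone suppresses alkene migration by ruthenium hydrides.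

Step 9
Reactants: 14 trans-fused bicyclic dienone ester
Product: 16 C9 enol triflate (C8=C9 tetrasubstituted; ring A enoate intact), via lithium enolate 15 (not isolated)
Conditions: LiBH(s-Bu)3 (1.05 equiv), THF, −78 °C; N-(5-chloropyridin-2-yl)bis(trifluoromethanesulfonimide), −78 → 0 °C
Reagents that add atoms: N-(5-chloropyridin-2-yl)bis(trifluoromethanesulfonimide), O=S(=O)(N(c1ccc(Cl)cn1)S(=O)(=O)C(F)(F)F)C(F)(F)F
Why: Conjugate hydride addition of the bulky borohydride to C7 of the enone (its carbonyl is blocked by quaternary C10, and the enone is a better acceptor than the α-branched ring A enoate at −78 °C with one equivalent) gives the regiodefined enolate 15, whose O-sulfonylation fixes the C8=C9 double bond.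

Step 10
Reactants: 16 C9 enol triflate; 17 carbon monoxide
Product: 18 bis-enoate diester (C11 methyl ester on C9, C8=C9; C19 methyl ester on C4, C3=C4)
Conditions: Pd(OAc)2 (10 mol %), dppf, CO (1 atm), MeOH, Et3N, DMF, 60 °C
Reagents that add atoms: carbon monoxide (17), [C-]#[O+]; methanol, CO
Why: Palladium-catalysed methoxycarbonylation of an enol triflate (oxidative addition to zerovalent palladium, CO insertion, methanolysis) installs C11 on C9 and is known to cope with tetrasubstituted cyclohexenyl triflates next to a quaternary carbon.

Step 11
Reactants: 18 bis-enoate diester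
Product: 20 C3-hydroxy diester (mixture at C3 and C4), via C3 pinacol boronate 19 (not isolated)
Conditions: CuCl (5 mol %), NaOt-Bu (10 mol %), DPEphos (5 mol %), B2pin2, MeOH (2 equiv), THF, rt; then 30% H2O2, pH 7 phosphate buffer, 0 °C → rt
Reagents that add atoms: bis(pinacolato)diboron (boron of 19 only), CC1(C)OB(OC1(C)C)B1OC(C)(C)C(C)(C)O1; hydrogen peroxide, OO
Why: Copper-catalysed conjugate borylation followed by C–B oxidation places oxygen on C3, the boryl-copper species adding only to the ring A enoate with its β-CH and not to the tetrasubstituted ring B enoate, and the configurations at C3 and C4 are irrelevant because both are reset in steps 12 to 15.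

Step 12
Reactants: 20 C3-hydroxy diester
Product: 21 β-keto ester (C3 ketone, C4–H, keto/enol and C4 epimer mixture)
Conditions: Dess–Martin periodinane, CH2Cl2, 0 °C → rt
Reagents that add atoms: none
Why: Dess–Martin oxidation of a secondary alcohol runs under near-neutral conditions, so the β-hydroxy ester should give the β-keto ester without β-elimination.

Step 13
Reactants: 21 β-keto ester; 2 iodomethane
Product: 22 C4-methylated keto diester (C18 methyl equatorial on the upper face, C19 ester axial on the lower face)
Conditions: MeI, K2CO3, acetone, rt → 40 °C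
Reagents that add atoms: iodomethane (2), CI
Why: C-alkylation of a stabilised β-keto ester enolate with a soft electrophile: iodomethane should approach C4 from the upper face, away from the axial C20 methyl that guards the lower face in a 1,3-relationship, which sets C4 with equatorial C18 and axial C19.

Step 14
Reactants: 22 C4-methylated keto diester
Product: 24 deconjugated keto diester (C8=C17 methylene, H-9 axial on the upper face, C11 ester equatorial), via dilithium bis-enolate 23 (not isolated)
Conditions: LiN(i-Pr)2 (3 equiv), DMPU, THF, −78 → −20 °C; cannulated into AcOH/THF, −78 °C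
Reagents that add atoms: none
Why: Deconjugative protonation of an extended ester enolate: the first equivalent of base masks the C3 ketone as its C2 enolate, the next removes a C17 proton (the γ-hydrogen held cis to the ester carbonyl), and kinetic α-protonation of the dienolate from the upper face opposite axial C20 sets C9 with axial hydrogen and equatorial ester while leaving the C8=C17 methylene.

Step 15
Reactants: 24 deconjugated keto diester
Product: 25 3,11,19-triol (C3 hydroxyl equatorial, lower face)
Conditions: LiAlH4 (excess), THF, 0 °C → reflux; aqueous work-up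
Reagents that add atoms: none
Why: Exhaustive hydride reduction: axial delivery to the C3 ketone from the upper face, opposite the axial C19 and C20 groups, sets the equatorial C3 alcohol as in other 4,4-disubstituted 3-ketones, and both esters go to primary alcohols without moving the isolated alkene.

Step 16
Reactants: 25 3,11,19-triol
Product: 26 3,19-O-isopropylidene C11 alcohol
Conditions: Me2C(OMe)2 (1.5 equiv), PPTS (cat.), acetone, rt
Reagents that add atoms: 2,2-dimethoxypropane, COC(C)(C)OC
Why: Acid-catalysed transketalisation ties the 1,3-related C3 and C19 hydroxyls into a chair dioxane, the only cyclic ketal within reach, and so singles out the C11 hydroxyl.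

Step 17
Reactants: 26 3,19-O-isopropylidene C11 alcohol
Product: 27 C11 aldehyde (β,γ-unsaturated, H-9 unchanged)
Conditions: Dess–Martin periodinane, pyridine, CH2Cl2, 0 °C
Reagents that add atoms: none
Why: Buffered Dess–Martin oxidation gives the β,γ-unsaturated aldehyde under non-basic conditions, which should avoid C9 epimerisation and migration of the C8=C17 bond into conjugation.

Step 18
Reactants: 27 C11 aldehyde; 28 2-(dichloromethyl)-4,4,5,5-tetramethyl-1,3,2-dioxaborolane
Product: 29 (E)-C11=C12 alkenyl pinacol boronate
Conditions: CrCl2 (8 equiv), LiI (4 equiv), Cl2CHBpin (2 equiv), THF, rt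
Reagents that add atoms: 2-(dichloromethyl)-4,4,5,5-tetramethyl-1,3,2-dioxaborolane (28), ClC(Cl)B1OC(C)(C)C(C)(C)O1
Why: Takai–Utimoto olefination with a geminal dichromium boryl reagent is non-basic, tolerates α-branched enolisable aldehydes and gives the E-alkenylboronate through the elimination geometry favoured by the bulky decalin residue.

Step 19
Reactants: 29 (E)-alkenyl pinacol boronate; 30 3-bromofuran-2(5H)-one
Product: 31 3,19-O-isopropylidene dienyl butenolide
Conditions: PdCl2(dppf) (5 mol %), K3PO4 (2 equiv), THF/H2O, 40 °C
Reagents that add atoms: 3-bromofuran-2(5H)-one (30), O=C1OCC=C1Br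
Why: Suzuki–Miyaura coupling of an alkenylboronate with an α-bromo enoate proceeds with retention of the E geometry, and the weak base at mild temperature should spare the butenolide and the doubly allylic C9–H.

Step 20
Reactants: 31 3,19-O-isopropylidene dienyl butenolide
Product: 32 3,19-diol (14-deoxy-11,12-didehydroandrographolide)
Conditions: AcOH/H2O (7:3), rt
Reagents that add atoms: none
Why: Aqueous acetic acid hydrolyses the isopropylidene ketal while being too weak to isomerise the exocyclic alkene or the dienyl lactone.

Step 21
Reactants: 32 3,19-diol; 33 acetic anhydride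
Product: 34 target, 19-O-acetyl-14-deoxy-11,12-didehydroandrographolide
Conditions: Ac2O (1.1 equiv), pyridine, CH2Cl2, 0 °C
Reagents that add atoms: acetic anhydride (33), CC(=O)OC(C)=O
Why: Kinetic acylation distinguishes the primary C19 hydroxyl from the secondary C3 hydroxyl flanked by quaternary C4, so one equivalent of anhydride at low temperature should give the 19-monoacetate.

Compound list

1 | (S)-(+)-carvone | CC1=CC[C@H](C(C)=C)CC1=O | starting material
2 | iodomethane | CI | starting material
3 | carvone lithium dienolate (α′-enolate) | CC1=CC[C@H](C(C)=C)C=C1O[Li] | intermediate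
4 | (5S)-6-methylcarvone, both epimers at the methyl-bearing carbon | CC1=CC[C@H](C(C)=C)C(C)C1=O | intermediate
5 | 4-iodobut-1-ene | C=CCCI | starting material
6 | 6-methylcarvone lithium dienolate | CC1=CC[C@H](C(C)=C)C(C)=C1O[Li] | intermediate
7 | (5R,6R)-6-(but-3-enyl)-2,6-dimethyl-5-(prop-1-en-2-yl)cyclohex-2-en-1-one, butenyl trans to isopropenyl | CC1=CC[C@H](C(C)=C)[C@@](C)(CCC=C)C1=O | intermediate
8 | allylic chloride, 5-(3-chloroprop-1-en-2-yl) analogue of 7 | CC1=CC[C@H](C(=C)CCl)[C@@](C)(CCC=C)C1=O | intermediate
9 | allylic acetate, 5-(3-acetoxyprop-1-en-2-yl) analogue of 7 | CC1=CC[C@H](C(=C)COC(C)=O)[C@@](C)(CCC=C)C1=O | intermediate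
10 | allylic alcohol, 5-(3-hydroxyprop-1-en-2-yl) analogue of 7 | CC1=CC[C@H](C(=C)CO)[C@@](C)(CCC=C)C1=O | intermediate
11 | enal, 5-(3-oxoprop-1-en-2-yl) analogue of 7 | CC1=CC[C@H](C(=C)C=O)[C@@](C)(CCC=C)C1=O | intermediate
12 | acrylic acid, 5-(1-carboxyvinyl) analogue of 7 | CC1=CC[C@H](C(=C)C(=O)O)[C@@](C)(CCC=C)C1=O | intermediate
13 | dialkylated carvone acrylate, methyl 2-[(1S-type C5) ring]acrylate with C10 methyl cis and C10 butenyl trans | CC1=CC[C@H](C(=C)C(=O)OC)[C@@](C)(CCC=C)C1=O | intermediate
14 | trans-fused bicyclic dienone ester (C3=C4 enoate, C7=C8 enone, C9 ketone) | CC1=CC[C@@H]2C(C(=O)OC)=CCC[C@@]2(C)C1=O | intermediate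
15 | C8=C9 lithium enolate of the 7,8-dihydro ketone | CC=1CC[C@@H]2C(C(=O)OC)=CCC[C@@]2(C)C=1O[Li] | intermediate
16 | C9 enol triflate | CC=1CC[C@@H]2C(C(=O)OC)=CCC[C@@]2(C)C=1OS(=O)(=O)C(F)(F)F | intermediate
17 | carbon monoxide | [C-]#[O+] | starting material
18 | bis-enoate diester (C11 and C19 methyl esters) | CC=1CC[C@@H]2C(C(=O)OC)=CCC[C@@]2(C)C=1C(=O)OC | intermediate
19 | C3 pinacol boronate, C3 and C4 unassigned | CC=1CC[C@@H]2C(C(=O)OC)C(B3OC(C)(C)C(C)(C)O3)CC[C@@]2(C)C=1C(=O)OC | intermediate
20 | C3-hydroxy diester, C3 and C4 unassigned | CC=1CC[C@@H]2C(C(=O)OC)C(O)CC[C@@]2(C)C=1C(=O)OC | intermediate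
21 | β-keto ester, C4 unassigned | CC=1CC[C@@H]2C(C(=O)OC)C(=O)CC[C@@]2(C)C=1C(=O)OC | intermediate
22 | C4-methylated keto diester (C18 equatorial, C19 ester axial and cis to C20) | CC=1CC[C@@H]2[C@](C)(C(=O)OC)C(=O)CC[C@@]2(C)C=1C(=O)OC | intermediate
23 | dilithium bis-enolate (C2=C3 ketone enolate, C17=C8–C9=C11 ester dienolate) | C=C1CC[C@@H]2[C@](C)(C(=O)OC)C(O[Li])=CC[C@@]2(C)C1=C(OC)O[Li] | intermediate
24 | deconjugated keto diester (C8=C17, H-9 cis to H-5) | C=C1CC[C@@H]2[C@](C)(C(=O)OC)C(=O)CC[C@@]2(C)[C@@H]1C(=O)OC | intermediate
25 | 3,11,19-triol (equatorial C3–OH cis to C19 and C20) | C=C1CC[C@@H]2[C@](C)(CO)[C@H](O)CC[C@@]2(C)[C@@H]1CO | intermediate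
26 | 3,19-O-isopropylidene C11 alcohol | C=C1CC[C@@H]2[C@]3(C)COC(C)(C)O[C@@H]3CC[C@@]2(C)[C@@H]1CO | intermediate
27 | 3,19-O-isopropylidene C11 aldehyde | C=C1CC[C@@H]2[C@]3(C)COC(C)(C)O[C@@H]3CC[C@@]2(C)[C@@H]1C=O | intermediate
28 | 2-(dichloromethyl)-4,4,5,5-tetramethyl-1,3,2-dioxaborolane | ClC(Cl)B1OC(C)(C)C(C)(C)O1 | starting material
29 | (E)-C11=C12 alkenyl pinacol boronate | C=C1CC[C@@H]2[C@]3(C)COC(C)(C)O[C@@H]3CC[C@@]2(C)[C@@H]1/C=C/B4OC(C)(C)C(C)(C)O4 | intermediate
30 | 3-bromofuran-2(5H)-one | O=C1OCC=C1Br | starting material
31 | 3,19-O-isopropylidene-14-deoxy-11,12-didehydroandrographolide | C=C1CC[C@@H]2[C@]3(C)COC(C)(C)O[C@@H]3CC[C@@]2(C)[C@@H]1/C=C/C1=CCOC1=O | intermediate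
32 | 14-deoxy-11,12-didehydroandrographolide (3,19-diol) | C=C1CC[C@@H]2[C@](C)(CO)[C@H](O)CC[C@@]2(C)[C@@H]1/C=C/C1=CCOC1=O | intermediate
33 | acetic anhydride | CC(=O)OC(C)=O | starting material
34 | 19-O-acetyl-14-deoxy-11,12-didehydroandrographolide (CNP0346413.1) | C=C1CC[C@@H]2[C@](C)(COC(C)=O)[C@H](O)CC[C@@]2(C)[C@@H]1/C=C/C1=CCOC1=O | target

Total step count: 21. Longest linear sequence: 21 steps from 1 (all coupling partners are purchased).

Steps most likely to fail

Step 8. The crowded, electron-poor acrylate may be engaged too slowly, so that intermolecular coupling of the butenyl ends or double-bond migration takes over. The fallback sets out from allylic alcohol 10 and moves the ring closure ahead of the oxidation-state adjustment. The free allylic hydroxyl makes the 1,1-disubstituted alkene electron-richer and is known to accelerate ruthenium metathesis. RuCl2(=CHPh)(PCy3)(SIMes) (second-generation Grubbs catalyst) in refluxing CH2Cl2 should give the bicyclic allylic alcohol F1. MnO2 should then give the bicyclic enal F2, and NaClO2/NaH2PO4/2-methylbut-2-ene the bicyclic enoic acid F3. MeI/K2CO3 brings the material back to the route at 14.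

Step 2. C-alkylation of the crowded enolate by an unactivated halide may be slow, with loss of the halide by elimination, proton transfer back to 4, or O-alkylation. The fallback sets out from 4 (through 6) and uses the far more reactive allyl bromide, which should enter on the same face and give 6-allyl-6-methylcarvone F4. The chain is then lengthened by one carbon. RhCl(PPh3)3-catalysed hydroboration with catecholborane is selective for the monosubstituted alkene and tolerant of the ketone, and should give the catechol boronate F5. Buffered H2O2 should give the primary alcohol F6, and Dess–Martin periodinane the aldehyde F7. Ph3P=CH2 at −78 °C should attack only the aldehyde and return to the route at 7.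

Step 14. Base may remove a C7 instead of a C17 proton, dianion formation may be incomplete, or the product may slip back into conjugation or be protonated on the wrong face. The fallback sets out from 22 and replaces the anionic chemistry by a photochemical deconjugation. NaBH4 in MeOH at 0 °C should first remove the light-sensitive ketone and give the equatorial C3-hydroxy conjugated diester F8. Irradiation at 254 nm in ether with a catalytic amine should trigger a 1,5-hydrogen shift to the ester carbonyl, which is geometrically possible only from C17. Ketonisation at C9 from the less hindered upper face should then give the deconjugated hydroxy diester F9. LiAlH4 returns to the route at 25.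

Further compounds

F1 | step 8 | bicyclic allylic alcohol (C19 hydroxymethyl on C3=C4, ring B enone) | CC1=CC[C@@H]2C(CO)=CCC[C@@]2(C)C1=O
F2 | step 8 | bicyclic enal (C19 aldehyde on C3=C4) | CC1=CC[C@@H]2C(C=O)=CCC[C@@]2(C)C1=O
F3 | step 8 | bicyclic enoic acid (C19 acid on C3=C4) | CC1=CC[C@@H]2C(C(=O)O)=CCC[C@@]2(C)C1=O
F4 | step 2 | 6-allyl-6-methylcarvone, allyl trans to isopropenyl | CC1=CC[C@H](C(C)=C)[C@@](C)(CC=C)C1=O
F5 | step 2 | catechol boronate of the 3-borylpropyl chain | CC1=CC[C@H](C(C)=C)[C@@](C)(CCCB2Oc3ccccc3O2)C1=O
F6 | step 2 | 6-(3-hydroxypropyl)-6-methylcarvone | CC1=CC[C@H](C(C)=C)[C@@](C)(CCCO)C1=O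
F7 | step 2 | 6-(3-oxopropyl)-6-methylcarvone | CC1=CC[C@H](C(C)=C)[C@@](C)(CCC=O)C1=O
F8 | step 14 | equatorial C3-hydroxy conjugated diester | CC=1CC[C@@H]2[C@](C)(C(=O)OC)[C@H](O)CC[C@@]2(C)C=1C(=O)OC
F9 | step 14 | deconjugated C3-hydroxy diester (C8=C17, H-9 cis to H-5) | C=C1CC[C@@H]2[C@](C)(C(=O)OC)[C@H](O)CC[C@@]2(C)[C@@H]1C(=O)OC
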